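**Strategy.** The tetrahydrofuran ring is numbered O1, C2 (guaiacyl), C3 (methyl), C4 (carrying benzylic C7'), C5. The feature exploited is that C3–C4(C7')–C5 is a masked 2-carboxycrotyl unit, so the plan rests on cutting C2–C3 and O1–C5 together. A geometrically pure (Z)-2-(ethoxycarbonyl)crotyl pinacolboronate adds to O-benzylvanillin through a closed chair under a chiral phosphoric acid. The oxygen so created then closes onto the ester carbonyl. This single operation should give the five-membered ring, two skeletal bonds, the trans C2/C3 pair in absolute form and an exocyclic C4=C7' acceptor. Conjugate arylation, equilibration at C4, reduction of C5 and one double debenzylation finish the target.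

Key step: step 4

**Remarks on the chemistry**
- Configuration: the target is (2R,3R,4R). The aryl group at C2 is trans to the methyl at C3, and that methyl is trans to the arylmethyl group at C4.
- Geometry: in the boronate the methyl group is cis to CO2Et and trans to CH2B. CO2Et outranks CH2B, so this isomer is Z, and it reacts like an E-type crotyl reagent to give the anti adduct.
- Assumption: the (R)-acid is taken to open the Re face of the aldehyde, as it does with simple allyl and (E)-crotyl pinacolboronates. If the sense were opposite, the (S)-acid would be used and nothing else would change.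
- Protection: both phenols travel as benzyl ethers. A free syringyl hydroxyl would be sulfonylated in the ring closure and would make the boronic acid prone to protodeboronation. One hydrogenolysis removes both groups. O-Benzylvanillin is bought as such.

**Step 1**
Reactants: 1 ethyl but-2-ynoate; 2 2-(chloromethyl)-4,4,5,5-tetramethyl-1,3,2-dioxaborolane
Product: 4 ethyl (Z)-2-[(4,4,5,5-tetramethyl-1,3,2-dioxaborolan-2-yl)methyl]but-2-enoate, via vinylalane 3 (not isolated)
Conditions: i-Bu2AlH (1.1 equiv), HMPA (2.2 equiv), THF, 0 °C; then 2 (1.1 equiv), 0 °C → rt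
Reagents that add atoms: diisobutylaluminium hydride, CC(C)C[AlH]CC(C)C (the i-Bu2Al unit is present only in 3; only its hydrogen stays in 4)
Why: Known conjugate syn-hydroalumination of an alkynoate puts aluminium on the α-carbon cis to the new β-hydrogen, and Matteson-type capture (boron ate complex, 1,2-shift expelling chloride) keeps that geometry, so CH2B ends trans to methyl.

**Step 2**
Reactants: 5 4-bromo-2,6-dimethoxyphenol
Product: 6 2-(benzyloxy)-5-bromo-1,3-dimethoxybenzene
Conditions: BnBr (1.2 equiv), K2CO3 (2 equiv), DMF, 60 °C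
Reagents that add atoms: benzyl bromide, BrCc1ccccc1
Why: Williamson etherification of the phenoxide, which works on 2,6-dimethoxyphenols and leaves the aryl bromide untouched.

**Step 3**
Reactants: 6 2-(benzyloxy)-5-bromo-1,3-dimethoxybenzene
Product: 9 [4-(benzyloxy)-3,5-dimethoxyphenyl]boronic acid, via aryllithium 7 (not isolated), via lithium aryltriisopropoxyborate 8 (not isolated)
Conditions: n-BuLi (1.1 equiv), THF, −78 °C; B(Oi-Pr)3 (1.5 equiv), −78 °C → rt; 1 M HCl
Reagents that add atoms: n-butyllithium, [Li]CCCC (lithium only in 7 and 8); triisopropyl borate, CC(C)OB(OC(C)C)OC(C)C; water, O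
Why: Bromine–lithium exchange at −78 °C outruns benzylic deprotonation, and borate trapping followed by acidic hydrolysis is the standard route to arylboronic acids.

**Step 4**
Reactants: 10 4-(benzyloxy)-3-methoxybenzaldehyde; 4 ethyl (Z)-2-[(4,4,5,5-tetramethyl-1,3,2-dioxaborolan-2-yl)methyl]but-2-enoate
Product: 13 (4R,5R)-5-[4-(benzyloxy)-3-methoxyphenyl]-4-methyl-3-methylideneoxolan-2-one (trans lactone), via O-boryl adduct 11 (not isolated), via hydroxy ester 12 (not isolated)
Conditions: 4 (1.2 equiv), (R)-TRIP [(R)-3,3'-bis(2,4,6-triisopropylphenyl)-1,1'-binaphthyl-2,2'-diyl hydrogen phosphate] (10 mol%), toluene (1 M), rt; then p-TsOH·H2O (20 mol%), rt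
Reagents that add atoms: none
Why: Proposed new method: the acid OH hydrogen-bonds to one pinacol oxygen, which raises the Lewis acidity of boron, while its P=O holds the formyl hydrogen; boron then takes up the aldehyde oxygen and the γ-carbon (C3) bonds to C2 in a closed six-membered chair with allylic transposition, turning the former B–CH2 into the exocyclic C7' methylene. The closest known reactions are the phosphoric-acid-catalysed allyl- and (E)-crotylboration of aromatic aldehydes with pinacolboronates and the achiral TfOH- or Sc(OTf)3-catalysed addition of 2-alkoxycarbonyl allylboronates with lactonisation; untested is the chiral acid on the ester-deactivated reagent, hence the high concentration and room temperature, at which the uncatalysed racemic addition of this sluggish pair should stay far behind. The one ring closes 5-exo-trig: O1, as its borate 11 or as the free hydroxyl of 12 after the p-TsOH·H2O finish, attacks the ester carbonyl C5 and ethoxide leaves. The C2/C3 relationship is controlled by the alkene geometry of 4, since the methyl group trans to CH2B and the aryl group both sit equatorial, which gives the anti adduct and so the trans lactone. The absolute sense (Re-face attack, R at C2 and with it R at C3) is controlled by the 3,3'-aryl pocket of the (R)-acid. The step therefore needs anti diastereoselectivity and one aldehyde face, secured by the isomeric purity of 4 and the two-point binding of 10, and it is buffered because heterolysis of the electron-rich C2–O1 bond would leave C3 untouched and reclose anti to the methyl group.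

**Step 5**
Reactants: 13 trans α-methylene lactone; 9 [4-(benzyloxy)-3,5-dimethoxyphenyl]boronic acid
Product: 15 (3R,4R,5R)-5-[4-(benzyloxy)-3-methoxyphenyl]-3-[4-(benzyloxy)-3,5-dimethoxybenzyl]-4-methyloxolan-2-one (all-trans lactone), via C4-epimer mixture 14 (not isolated)
Conditions: 9 (1.5 equiv), [Rh(cod)OH]2 (2.5 mol%; cod = cycloocta-1,5-diene), dioxane/H2O 10:1, rt → 40 °C; silica plug, solvent switch; DBU (1 equiv), toluene, 80 °C
Reagents that add atoms: none
Why: In this Hayashi–Miyaura-type 1,4-addition the aryl–rhodium species carbometalates the unhindered C7' terminus and water protonates the oxa-π-allyl rhodium enolate without reliable facial bias, so DBU then equilibrates C4, the only acidic stereocentre, to the all-trans lactone with the benzyl group anti to the C3 methyl.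

**Step 6**
Reactants: 15 all-trans lactone
Product: 16 (1R,2R,3R)-1-[4-(benzyloxy)-3-methoxyphenyl]-3-[4-(benzyloxy)-3,5-dimethoxybenzyl]-2-methylbutane-1,4-diol
Conditions: LiAlH4 (1.5 equiv), THF, 0 °C → rt; aqueous Rochelle salt work-up
Reagents that add atoms: none
Why: Standard LiAlH4 reduction of a lactone to the 1,4-diol is faster than enolisation, so C4 keeps its configuration and the benzyl ethers, C2 and C3 are not affected.

**Step 7**
Reactants: 16 1,4-diol
Product: 18 (2R,3R,4R)-2-[4-(benzyloxy)-3-methoxyphenyl]-4-[4-(benzyloxy)-3,5-dimethoxybenzyl]-3-methyloxolane, via primary monotosylate 17 (not isolated)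
Conditions: TsCl (1.1 equiv), Et3N (3 equiv), DMAP (10 mol%), CH2Cl2, 0 °C → 40 °C
Reagents that add atoms: p-toluenesulfonyl chloride, Cc1ccc(cc1)S(=O)(=O)Cl (the tosyl group is present only in 17)
Why: Selective sulfonylation of the unhindered primary hydroxyl and 5-exo-tet Williamson-type displacement by the benzylic hydroxyl break no bond at a stereocentre, so C2 is retained, unlike in a cyclodehydration through a benzylic cation.

**Step 8**
Reactants: 18 bis(benzyl ether) of the target
Product: 19 4-{[(3R,4R,5R)-5-(4-hydroxy-3-methoxyphenyl)-4-methyloxolan-3-yl]methyl}-2,6-dimethoxyphenol (target; 2R,3R,4R in the numbering used here)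
Conditions: H2 (1 atm), 10% Pd/C, EtOAc, rt, stopped at full conversion
Reagents that add atoms: none
Why: Catalytic hydrogenolysis cleaves aryl benzyl ethers much faster than the ring C2–O1 bond in a neutral aprotic solvent at 1 atm, so both phenols are released at once and no stereocentre is involved.

**Compound list**
1 | ethyl but-2-ynoate | CC#CC(=O)OCC | starting material
2 | 2-(chloromethyl)-4,4,5,5-tetramethyl-1,3,2-dioxaborolane | ClCB1OC(C)(C)C(C)(C)O1 | starting material
3 | ethyl (E)-2-(diisobutylalumanyl)but-2-enoate (Al cis to the vinylic H, methyl cis to the ester) | C/C=C(/[Al](CC(C)C)CC(C)C)C(=O)OCC | intermediate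
4 | ethyl (Z)-2-[(4,4,5,5-tetramethyl-1,3,2-dioxaborolan-2-yl)methyl]but-2-enoate | C/C=C(/CB1OC(C)(C)C(C)(C)O1)C(=O)OCC | intermediate
5 | 4-bromo-2,6-dimethoxyphenol | COc1cc(Br)cc(OC)c1O | starting material
6 | 2-(benzyloxy)-5-bromo-1,3-dimethoxybenzene | COc1cc(Br)cc(OC)c1OCc1ccccc1 | intermediate
7 | [4-(benzyloxy)-3,5-dimethoxyphenyl]lithium | [Li]c1cc(OC)c(OCc2ccccc2)c(OC)c1 | intermediate
8 | lithium [4-(benzyloxy)-3,5-dimethoxyphenyl]triisopropoxyborate | [Li+].CC(C)O[B-](OC(C)C)(OC(C)C)c1cc(OC)c(OCc2ccccc2)c(OC)c1 | intermediate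
9 | [4-(benzyloxy)-3,5-dimethoxyphenyl]boronic acid | OB(O)c1cc(OC)c(OCc2ccccc2)c(OC)c1 | intermediate
10 | 4-(benzyloxy)-3-methoxybenzaldehyde | COc1cc(C=O)ccc1OCc1ccccc1 | starting material
11 | ethyl (3R,4R)-4-[4-(benzyloxy)-3-methoxyphenyl]-3-methyl-2-methylidene-4-[(4,4,5,5-tetramethyl-1,3,2-dioxaborolan-2-yl)oxy]butanoate | COc1cc([C@H](OB2OC(C)(C)C(C)(C)O2)[C@H](C)C(=C)C(=O)OCC)ccc1OCc1ccccc1 | intermediate
12 | ethyl (3R,4R)-4-[4-(benzyloxy)-3-methoxyphenyl]-4-hydroxy-3-methyl-2-methylidenebutanoate | COc1cc([C@H](O)[C@H](C)C(=C)C(=O)OCC)ccc1OCc1ccccc1 | intermediate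
13 | (4R,5R)-5-[4-(benzyloxy)-3-methoxyphenyl]-4-methyl-3-methylideneoxolan-2-one | COc1cc([C@@H]2OC(=O)C(=C)[C@H]2C)ccc1OCc1ccccc1 | intermediate
14 | (4R,5R)-5-[4-(benzyloxy)-3-methoxyphenyl]-3-[4-(benzyloxy)-3,5-dimethoxybenzyl]-4-methyloxolan-2-one, mixture of epimers at the α-carbon (C4 of the target) | COc1cc([C@@H]2OC(=O)C(Cc3cc(OC)c(OCc4ccccc4)c(OC)c3)[C@H]2C)ccc1OCc1ccccc1 | intermediate
15 | (3R,4R,5R)-5-[4-(benzyloxy)-3-methoxyphenyl]-3-[4-(benzyloxy)-3,5-dimethoxybenzyl]-4-methyloxolan-2-one | COc1cc([C@@H]2OC(=O)[C@H](Cc3cc(OC)c(OCc4ccccc4)c(OC)c3)[C@H]2C)ccc1OCc1ccccc1 | intermediate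
16 | (1R,2R,3R)-1-[4-(benzyloxy)-3-methoxyphenyl]-3-[4-(benzyloxy)-3,5-dimethoxybenzyl]-2-methylbutane-1,4-diol | COc1cc([C@H](O)[C@H](C)[C@H](CO)Cc2cc(OC)c(OCc3ccccc3)c(OC)c2)ccc1OCc1ccccc1 | intermediate
17 | (2R,3R,4R)-4-[4-(benzyloxy)-3-methoxyphenyl]-2-[4-(benzyloxy)-3,5-dimethoxybenzyl]-4-hydroxy-3-methylbutyl 4-methylbenzenesulfonate | COc1cc([C@H](O)[C@H](C)[C@H](COS(=O)(=O)c2ccc(C)cc2)Cc2cc(OC)c(OCc3ccccc3)c(OC)c2)ccc1OCc1ccccc1 | intermediate
18 | (2R,3R,4R)-2-[4-(benzyloxy)-3-methoxyphenyl]-4-[4-(benzyloxy)-3,5-dimethoxybenzyl]-3-methyloxolane | COc1cc([C@@H]2OC[C@H](Cc3cc(OC)c(OCc4ccccc4)c(OC)c3)[C@H]2C)ccc1OCc1ccccc1 | intermediate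
19 | 4-{[(3R,4R,5R)-5-(4-hydroxy-3-methoxyphenyl)-4-methyloxolan-3-yl]methyl}-2,6-dimethoxyphenol | COc1cc([C@@H]2OC[C@H](Cc3cc(OC)c(O)c(OC)c3)[C@H]2C)ccc1O | target

**Step count.** Total: 8 steps. Longest linear sequence: 6 steps (1 → 4 → 5 → 6 → 7 → 8, or equally 2 → 3 → 5 → 6 → 7 → 8).

**Steps most likely to fail**

1. **Step 4 (the step with the new-method label).**
   - What may go wrong: a weak acid may accelerate the electron-poor boronate and electron-rich aldehyde too little, so conversion stalls or the unselective thermal pathway takes over. The ester carbonyl may also compete for the hydrogen bond and erode facial selectivity.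
   - Fallback, known chemistry only, from 10 back to 13. The established phosphoric-acid-catalysed crotylboration of 10 with commercial (E)-crotylboronic acid pinacol ester and the same (R)-acid (toluene, −30 °C) gives (1R,2R)-1-[4-(benzyloxy)-3-methoxyphenyl]-2-methylbut-3-en-1-ol F1.
   - Hydroboration with 9-BBN and H2O2/NaOH oxidation gives (1R,2R)-1-[4-(benzyloxy)-3-methoxyphenyl]-2-methylbutane-1,4-diol F2.
   - TEMPO/PhI(OAc)2 oxidises the primary alcohol through the lactol to (4R,5R)-5-[4-(benzyloxy)-3-methoxyphenyl]-4-methyloxolan-2-one F3.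
   - LDA followed by Eschenmoser's salt (dimethylmethylideneammonium iodide) gives the α-(dimethylaminomethyl) lactone F4. MeI converts it to the trimethylammonium iodide F5, and NaHCO3-induced elimination installs the exocyclic methylene and returns 13.
   - C2 and C3 are then set by a reaction proven on aromatic aldehydes, at the price of a longer sequence.

2. **Step 5.**
   - What may go wrong: the exocyclic double bond may migrate into the ring under rhodium hydride or base, which would erase C3. Protodeboronation of the electron-rich boronic acid may outrun transmetalation. Heck-type β-hydride elimination may replace protonation.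
   - Fallback, from 6 and 13 back to 14 and so to 15. Bromine–lithium exchange of 6 gives 7 as in step 3. CuBr·SMe2 (0.5 equiv per 7) converts it to lithium bis[4-(benzyloxy)-3,5-dimethoxyphenyl]cuprate F6.
   - F6 adds 1,4 to 13 in THF at −78 °C under aprotic conditions free of metal hydride. An NH4Cl quench gives 14, which enters the DBU equilibration unchanged. This also bypasses step 3.

3. **Step 8.**
   - What may go wrong: hydrogenolytic opening of the benzylic C2–O1 bond may compete with O-debenzylation, most of all once the para-phenol has been freed.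
   - Fallback, from 18 to 19. A non-reductive Lewis-acid debenzylation with BCl3 and pentamethylbenzene as benzyl-cation scavenger (CH2Cl2, −78 °C, quenched cold) removes only the aryl benzyl ethers.
   - Any transient ionisation at C2 would reclose to the same 2,3-trans ring. This fallback makes no new compound (F0).

**Further compounds**
F1 | step 4 | (1R,2R)-1-[4-(benzyloxy)-3-methoxyphenyl]-2-methylbut-3-en-1-ol | COc1cc([C@H](O)[C@H](C)C=C)ccc1OCc1ccccc1
F2 | step 4 | (1R,2R)-1-[4-(benzyloxy)-3-methoxyphenyl]-2-methylbutane-1,4-diol | COc1cc([C@H](O)[C@H](C)CCO)ccc1OCc1ccccc1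
F3 | step 4 | (4R,5R)-5-[4-(benzyloxy)-3-methoxyphenyl]-4-methyloxolan-2-one | COc1cc([C@@H]2OC(=O)C[C@H]2C)ccc1OCc1ccccc1
F4 | step 4 | (3S,4R,5R)-5-[4-(benzyloxy)-3-methoxyphenyl]-3-[(dimethylamino)methyl]-4-methyloxolan-2-one | COc1cc([C@@H]2OC(=O)[C@H](CN(C)C)[C@H]2C)ccc1OCc1ccccc1
F5 | step 4 | {(3S,4R,5R)-5-[4-(benzyloxy)-3-methoxyphenyl]-4-methyl-2-oxooxolan-3-yl}-N,N,N-trimethylmethanaminium iodide | [I-].COc1cc([C@@H]2OC(=O)[C@H](C[N+](C)(C)C)[C@H]2C)ccc1OCc1ccccc1
F6 | step 5 | lithium bis[4-(benzyloxy)-3,5-dimethoxyphenyl]cuprate | [Li+].COc1cc(cc(OC)c1OCc1ccccc1)[Cu-]c1cc(OC)c(OCc2ccccc2)c(OC)c1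
F0 | step 8 | none | none
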